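**Retrosynthetic overview**

- Feature: ring B (C4a, C5, C6, C7, C8, C8a; isochromene numbering) holds the C7 methyl/acyloxy carbon between the C6 and C8 carbonyls, so it is 2-methylcyclohexane-1,3-dione at a higher oxidation level. The atoms O2=C1–C8a=C4a of a 2-formyl enone form a 1-oxadiene that can take C3 and C4 from a terminal alkyne.
- Late disconnections: phenol MOM ethers; the C4a=C5 double bond (DDQ dehydrogenation of a 4H-pyran); the C6 ketone (from a silyl-protected carbinol).
- Ring A: the C4–C4a and O2–C3 bonds are formed between formyl enone 10 and enyne acetate 12.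
- Formyl enone 10 comes from 2-methylcyclohexane-1,3-dione: C7–O bond by enolate attack on the diaroyl peroxide of MOM-protected orsellinic acid, enzymatic desymmetrising reduction (sets C7), silylation, formylation at C8a, DDQ.
- Ring order: ring B is bought, ring A is closed in step 10, and the cross-conjugated dione chromophore is finished afterwards.

Key step: step 10

Assumptions: atom labels O2, C1, C3–C8a refer to the isochromene skeleton of the target. The ketoreductase is chosen from a panel so that the carbonyl reduced leaves the ester-bearing carbon S. The carbinol is drawn S (hydroxyl cis to the ester oxygen), but its configuration is irrelevant because C6 is reoxidised in step 12. Alcohol 11 is bought as the E isomer.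

**Step 1**
Reactants: 1 orsellinic acid
Product: 2 methoxymethyl 2,4-bis(methoxymethoxy)-6-methylbenzoate
Conditions: NaH, MOMCl, DMF, 0 °C → rt
Reagents that add atoms: chloromethyl methyl ether, COCCl
Why: O-alkylation (MOM protection) of the trianion at the carboxylate and both phenoxides; NaH is used because the hydrogen-bonded ortho phenol resists amine bases.

**Step 2**
Reactants: 2 methoxymethyl 2,4-bis(methoxymethoxy)-6-methylbenzoate
Product: 3 2,4-bis(methoxymethoxy)-6-methylbenzoic acid
Conditions: LiOH, THF/H2O, 50 °C; then 1 M HCl to pH 4, 0 °C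
Reagents that add atoms: lithium hydroxide, [Li+].[OH-]
Why: saponification by acyl–oxygen cleavage of the activated acyloxymethyl ester, while the aryl MOM ethers are inert to hydroxide and survive the brief cold acidification.

**Step 3**
Reactants: 3 2,4-bis(methoxymethoxy)-6-methylbenzoic acid (two molecules)
Product: 4 bis[2,4-bis(methoxymethoxy)-6-methylbenzoyl] peroxide
Conditions: DCC, H2O2 (50% aq.), CH2Cl2, 0 °C
Reagents that add atoms: hydrogen peroxide, OO
Why: carbodiimide-mediated diacyl peroxide synthesis (H2O2 attacks the O-acylisourea and the resulting peracid is acylated by a second O-acylisourea), which needs no acid chloride and liberates no HCl, so the MOM ethers are safe.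

**Step 4**
Reactants: 5 2-methylcyclohexane-1,3-dione; 4 bis[2,4-bis(methoxymethoxy)-6-methylbenzoyl] peroxide
Product: 6 1-methyl-2,6-dioxocyclohexyl 2,4-bis(methoxymethoxy)-6-methylbenzoate
Conditions: NaH, DMF, 0 °C; then 4, 0 °C → rt; dilute HCl work-up (pH 4)
Reagents that add atoms: none
Why: electrophilic C-acyloxylation of a 2-substituted 1,3-dicarbonyl enolate with a diacyl peroxide (attack of the soft enolate carbon on a peroxide oxygen), which makes the hindered tertiary ester without an esterification, the ortho substituents shielding the peroxide carbonyls from acyl transfer.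

**Step 5**
Reactants: 6 1-methyl-2,6-dioxocyclohexyl 2,4-bis(methoxymethoxy)-6-methylbenzoate
Product: 7 (1S,2S)-2-hydroxy-1-methyl-6-oxocyclohexyl 2,4-bis(methoxymethoxy)-6-methylbenzoate
Conditions: ketoreductase (from a screened panel), NADP+ (cat.), i-PrOH, phosphate buffer pH 7, DMSO (10%), 30 °C
Reagents that add atoms: none
Why: enzymatic desymmetrising reduction of a prochiral 2,2-disubstituted cyclohexane-1,3-dione, in which the active site selects one enantiotopic carbonyl and one face, fixing the quaternary carbon (C7 of the target) as S and the carbinol as S; the doubly ortho-substituted benzoate is too hindered to migrate to the new hydroxyl.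

**Step 6**
Reactants: 7 (1S,2S)-2-hydroxy-1-methyl-6-oxocyclohexyl 2,4-bis(methoxymethoxy)-6-methylbenzoate
Product: 8 (1S,2S)-2-[(tert-butyldimethylsilyl)oxy]-1-methyl-6-oxocyclohexyl 2,4-bis(methoxymethoxy)-6-methylbenzoate
Conditions: TBSOTf, 2,6-lutidine, CH2Cl2, −78 → 0 °C
Reagents that add atoms: tert-butyldimethylsilyl triflate, CC(C)(C)[Si](C)(C)OS(=O)(=O)C(F)(F)F
Why: silyl ether formation with the reactive triflate, required for a secondary hydroxyl next to a fully substituted carbon, which blocks retro-aldol cleavage and acyl migration in the basic step that follows.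

**Step 7**
Reactants: 8 (1S,2S)-2-[(tert-butyldimethylsilyl)oxy]-1-methyl-6-oxocyclohexyl 2,4-bis(methoxymethoxy)-6-methylbenzoate
Product: 9 (1S,2S,5Z)-2-[(tert-butyldimethylsilyl)oxy]-5-(hydroxymethylidene)-1-methyl-6-oxocyclohexyl 2,4-bis(methoxymethoxy)-6-methylbenzoate
Conditions: LiHMDS, THF, −78 °C; HCO2CH2CF3, −78 → 0 °C; aq. NH4Cl
Reagents that add atoms: 2,2,2-trifluoroethyl formate, O=COCC(F)(F)F
Why: crossed Claisen formylation of the lithium enolate, regiochemically unambiguous because only ring C5 (the future C8a) bears α-hydrogens, with the product resting as the chelated Z-hydroxymethylene ketone and the hindered ester untouched at low temperature.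

**Step 8**
Reactants: 9 (1S,2S,5Z)-2-[(tert-butyldimethylsilyl)oxy]-5-(hydroxymethylidene)-1-methyl-6-oxocyclohexyl 2,4-bis(methoxymethoxy)-6-methylbenzoate
Product: 10 (1S,2S)-2-[(tert-butyldimethylsilyl)oxy]-5-formyl-1-methyl-6-oxocyclohex-4-en-1-yl 2,4-bis(methoxymethoxy)-6-methylbenzoate
Conditions: DDQ, 1,4-dioxane, rt
Reagents that add atoms: none
Why: DDQ dehydrogenation of a 2-hydroxymethylene ketone to the 2-formyl enone (hydride abstraction from the allylic ring CH2, the future C4a, then loss of the enol proton); the stereocentres are untouched, and the aryl methyl group, meta to both alkoxy groups, is not activated toward DDQ.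

**Step 9**
Reactants: 11 (2E)-pent-2-en-4-yn-1-ol
Product: 12 (2E)-pent-2-en-4-yn-1-yl acetate
Conditions: Ac2O, pyridine, DMAP (cat.), CH2Cl2, 0 °C
Reagents that add atoms: acetic anhydride, CC(=O)OC(C)=O
Why: DMAP-catalysed acetylation of a primary allylic alcohol, leaving the terminal alkyne and the E alkene unchanged.

**Step 10**
Reactants: 10 (1S,2S)-2-[(tert-butyldimethylsilyl)oxy]-5-formyl-1-methyl-6-oxocyclohex-4-en-1-yl 2,4-bis(methoxymethoxy)-6-methylbenzoate; 12 (2E)-pent-2-en-4-yn-1-yl acetate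
Product: 14 (6S,7S)-3-[(1E)-3-acetoxyprop-1-en-1-yl]-6-[(tert-butyldimethylsilyl)oxy]-7-methyl-8-oxo-4a,5,6,7-tetrahydro-8H-isochromen-7-yl 2,4-bis(methoxymethoxy)-6-methylbenzoate as its C4a epimers, via alkynyl hydroxymethylene ketone 13 (not isolated)
Conditions: (CuOTf)2·PhMe (10 mol % Cu), i-Pr2NEt (0.3 equiv), CH2Cl2, 0 °C → rt, argon
Reagents that add atoms: none
Why: Proposed new method: monovalent copper and the amine convert enyne 12 into a copper acetylide, which adds through its terminal carbon to C4a of 10, the β-carbon of an alkene activated by both the C1 formyl group and the C8 ketone, and proton transfer from the ammonium salt leaves the β-keto aldehyde enol 13 and returns the catalyst. The same copper triflate then binds the triple bond of 13 as a π-acid, the C1 enol (or formyl) oxygen attacks C3, and protodemetalation gives the 4H-pyran, so that C4–C4a and O2–C3 are formed in one flask. The closest known reaction types are the copper-catalysed conjugate addition of terminal alkynes to alkylidene 1,3-dicarbonyl acceptors and the coinage-metal-catalysed cycloisomerisation of 3-substituted alk-4-yn-1-ones to 4H-pyrans, whose combination on a cyclic 2-formyl enone has not been shown. Ring A closes in the 6-endo-dig mode. The one new stereocentre, C4a, is not controlled and need not be, because step 13 removes its hydrogen. The step needs 1,4- over 1,2-addition (favoured by the soft copper acetylide, by a tertiary amine that cannot form an iminium ion and by the double activation of C4a), closure through O2 and not O8 (O8 is flanked by the fully substituted C7, the aldehyde-derived oxygen is the less hindered one) and 6-endo over 5-exo attack (the alkenyl group on C3 stabilises positive charge at that carbon of the metal-bound alkyne).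

**Step 11**
Reactants: 14 (6S,7S)-3-[(1E)-3-acetoxyprop-1-en-1-yl]-6-[(tert-butyldimethylsilyl)oxy]-7-methyl-8-oxo-4a,5,6,7-tetrahydro-8H-isochromen-7-yl 2,4-bis(methoxymethoxy)-6-methylbenzoate
Product: 15 (6S,7S)-3-[(1E)-3-acetoxyprop-1-en-1-yl]-6-hydroxy-7-methyl-8-oxo-4a,5,6,7-tetrahydro-8H-isochromen-7-yl 2,4-bis(methoxymethoxy)-6-methylbenzoate
Conditions: HF·pyridine, pyridine, THF, 0 °C → rt
Reagents that add atoms: none
Why: fluoride-mediated desilylation under buffered, non-basic conditions, which the acetate, the MOM ethers and the 4H-pyran should tolerate and which generates no free alkoxide, so neither retro-aldol cleavage nor acyl migration is expected.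

**Step 12**
Reactants: 15 (6S,7S)-3-[(1E)-3-acetoxyprop-1-en-1-yl]-6-hydroxy-7-methyl-8-oxo-4a,5,6,7-tetrahydro-8H-isochromen-7-yl 2,4-bis(methoxymethoxy)-6-methylbenzoate
Product: 16 (7S)-3-[(1E)-3-acetoxyprop-1-en-1-yl]-7-methyl-6,8-dioxo-4a,5,7,8-tetrahydro-6H-isochromen-7-yl 2,4-bis(methoxymethoxy)-6-methylbenzoate
Conditions: DMP, pyridine, CH2Cl2, 0 °C → rt
Reagents that add atoms: none
Why: Dess–Martin oxidation of the secondary alcohol to the C6 ketone under buffered conditions; C7 carries no hydrogen and cannot epimerise.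

**Step 13**
Reactants: 16 (7S)-3-[(1E)-3-acetoxyprop-1-en-1-yl]-7-methyl-6,8-dioxo-4a,5,7,8-tetrahydro-6H-isochromen-7-yl 2,4-bis(methoxymethoxy)-6-methylbenzoate
Product: 17 (7S)-3-[(1E)-3-acetoxyprop-1-en-1-yl]-7-methyl-6,8-dioxo-7,8-dihydro-6H-isochromen-7-yl 2,4-bis(methoxymethoxy)-6-methylbenzoate
Conditions: DDQ, CH2Cl2, 0 °C → rt
Reagents that add atoms: none
Why: DDQ dehydrogenation of a 4H-pyran, in which hydride is taken from C4a to give a pyrylium ion that loses the C5 proton (α to the C6 ketone), forming the C4a=C5 bond of the 6H-isochromene-6,8-dione and erasing the C4a stereocentre.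

**Step 14**
Reactants: 17 (7S)-3-[(1E)-3-acetoxyprop-1-en-1-yl]-7-methyl-6,8-dioxo-7,8-dihydro-6H-isochromen-7-yl 2,4-bis(methoxymethoxy)-6-methylbenzoate
Product: 18 (7S)-3-[(1E)-3-acetoxyprop-1-en-1-yl]-7-methyl-6,8-dioxo-7,8-dihydro-6H-isochromen-7-yl 2,4-dihydroxy-6-methylbenzoate
Conditions: TFA, CH2Cl2, H2O (trace), 0 °C → rt
Reagents that add atoms: none
Why: acid-catalysed cleavage of the two aryl MOM acetals; the tertiary C7 ester cannot ionise because it is flanked by two carbonyls, the primary allylic acetate should hold at this temperature, and C7 is not affected.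

**Compound list**

1 | orsellinic acid | Cc1cc(O)cc(O)c1C(=O)O | starting material
2 | methoxymethyl 2,4-bis(methoxymethoxy)-6-methylbenzoate | COCOC(=O)c1c(C)cc(OCOC)cc1OCOC | intermediate
3 | 2,4-bis(methoxymethoxy)-6-methylbenzoic acid | COCOc1cc(OCOC)cc(C)c1C(=O)O | intermediate
4 | bis[2,4-bis(methoxymethoxy)-6-methylbenzoyl] peroxide | COCOc1cc(OCOC)cc(C)c1C(=O)OOC(=O)c1c(C)cc(OCOC)cc1OCOC | intermediate
5 | 2-methylcyclohexane-1,3-dione | CC1C(=O)CCCC1=O | starting material
6 | 1-methyl-2,6-dioxocyclohexyl 2,4-bis(methoxymethoxy)-6-methylbenzoate | CC1(OC(=O)c2c(C)cc(OCOC)cc2OCOC)C(=O)CCCC1=O | intermediate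
7 | (1S,2S)-2-hydroxy-1-methyl-6-oxocyclohexyl 2,4-bis(methoxymethoxy)-6-methylbenzoate | C1CC[C@H](O)[C@](C)(OC(=O)c2c(C)cc(OCOC)cc2OCOC)C1=O | intermediate
8 | (1S,2S)-2-[(tert-butyldimethylsilyl)oxy]-1-methyl-6-oxocyclohexyl 2,4-bis(methoxymethoxy)-6-methylbenzoate | C1CC[C@H](O[Si](C)(C)C(C)(C)C)[C@](C)(OC(=O)c2c(C)cc(OCOC)cc2OCOC)C1=O | intermediate
9 | (1S,2S,5Z)-2-[(tert-butyldimethylsilyl)oxy]-5-(hydroxymethylidene)-1-methyl-6-oxocyclohexyl 2,4-bis(methoxymethoxy)-6-methylbenzoate | O/C=C1/CC[C@H](O[Si](C)(C)C(C)(C)C)[C@](C)(OC(=O)c2c(C)cc(OCOC)cc2OCOC)C1=O | intermediate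
10 | (1S,2S)-2-[(tert-butyldimethylsilyl)oxy]-5-formyl-1-methyl-6-oxocyclohex-4-en-1-yl 2,4-bis(methoxymethoxy)-6-methylbenzoate | O=CC1=CC[C@H](O[Si](C)(C)C(C)(C)C)[C@](C)(OC(=O)c2c(C)cc(OCOC)cc2OCOC)C1=O | intermediate
11 | (2E)-pent-2-en-4-yn-1-ol | OC/C=C/C#C | starting material
12 | (2E)-pent-2-en-4-yn-1-yl acetate | CC(=O)OC/C=C/C#C | intermediate
13 | (1S,2S,5Z)-4-[(3E)-5-acetoxypent-3-en-1-yn-1-yl]-2-[(tert-butyldimethylsilyl)oxy]-5-(hydroxymethylidene)-1-methyl-6-oxocyclohexyl 2,4-bis(methoxymethoxy)-6-methylbenzoate, both C4 epimers (not isolated) | CC(=O)OC/C=C/C#CC1C[C@H](O[Si](C)(C)C(C)(C)C)[C@](C)(OC(=O)c2c(C)cc(OCOC)cc2OCOC)C(=O)/C1=C\O | intermediate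
14 | (6S,7S)-3-[(1E)-3-acetoxyprop-1-en-1-yl]-6-[(tert-butyldimethylsilyl)oxy]-7-methyl-8-oxo-4a,5,6,7-tetrahydro-8H-isochromen-7-yl 2,4-bis(methoxymethoxy)-6-methylbenzoate, both C4a epimers | CC(=O)OC/C=C/C1=CC2C[C@H](O[Si](C)(C)C(C)(C)C)[C@](C)(OC(=O)c3c(C)cc(OCOC)cc3OCOC)C(=O)C2=CO1 | intermediate
15 | (6S,7S)-3-[(1E)-3-acetoxyprop-1-en-1-yl]-6-hydroxy-7-methyl-8-oxo-4a,5,6,7-tetrahydro-8H-isochromen-7-yl 2,4-bis(methoxymethoxy)-6-methylbenzoate, both C4a epimers | CC(=O)OC/C=C/C1=CC2C[C@H](O)[C@](C)(OC(=O)c3c(C)cc(OCOC)cc3OCOC)C(=O)C2=CO1 | intermediate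
16 | (7S)-3-[(1E)-3-acetoxyprop-1-en-1-yl]-7-methyl-6,8-dioxo-4a,5,7,8-tetrahydro-6H-isochromen-7-yl 2,4-bis(methoxymethoxy)-6-methylbenzoate, both C4a epimers | CC(=O)OC/C=C/C1=CC2CC(=O)[C@](C)(OC(=O)c3c(C)cc(OCOC)cc3OCOC)C(=O)C2=CO1 | intermediate
17 | (7S)-3-[(1E)-3-acetoxyprop-1-en-1-yl]-7-methyl-6,8-dioxo-7,8-dihydro-6H-isochromen-7-yl 2,4-bis(methoxymethoxy)-6-methylbenzoate | CC(=O)OC/C=C/C1=CC2=CC(=O)[C@](C)(OC(=O)c3c(C)cc(OCOC)cc3OCOC)C(=O)C2=CO1 | intermediate
18 | (7S)-3-[(1E)-3-acetoxyprop-1-en-1-yl]-7-methyl-6,8-dioxo-7,8-dihydro-6H-isochromen-7-yl 2,4-dihydroxy-6-methylbenzoate | CC(=O)OC/C=C/C1=CC2=CC(=O)[C@](C)(OC(=O)c3c(C)cc(O)cc3O)C(=O)C2=CO1 | target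

**Step count**

Total: 14 steps. Longest linear sequence: 13 steps (steps 1–8 and 10–14, from orsellinic acid).

**Steps most likely to fail**

1. Step 10. The acetylide may add to the formyl carbon instead of C4a. The amine may deprotonate C5 of the formyl enone, with loss of the silanol or self-condensation. The enol may close in the 5-exo mode or through O8. The fallback sets out from ketone 8 and alcohol 11 and returns at alcohol 15. It makes the C4–C4a bond on the plain enone and closes ring A afterwards, each by an established reaction type.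
   - Ketone 8 would be dehydrogenated with IBX (DMSO/fluorobenzene, 70 °C) to the cyclohexenone F1.
   - Alcohol 11 would be silylated (TBSCl, imidazole, CH2Cl2) to the silyl ether F2.
   - F2 would be converted into its dimethylalkynylalane (n-BuLi, then Me2AlCl) and added 1,4 to F1 under Ni(acac)2/DIBAL-H catalysis (Et2O, −5 °C), the known conjugate alkynylation of cyclic enones, giving the alkynyl ketone F3.
   - Formylation as in step 7 (LiHMDS, HCO2CH2CF3) would give the hydroxymethylene ketone F4.
   - (Ph3P)AuCl/AgOTf in CH2Cl2 would close ring A by the known 6-endo-dig cycloisomerisation of 3-substituted alk-4-yn-1-ones, giving the bis-silyl 4H-pyran F5.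
   - HF·pyridine would remove both silyl groups to give the diol F6.
   - Acetylation of the primary allylic hydroxyl in preference to the hindered C6 hydroxyl (Ac2O, 2,4,6-collidine, CH2Cl2, −20 °C) would give 15.

2. Step 5. No enzyme of the panel may accept the bulky aryl ester, or discrimination between the two enantiotopic carbonyls may be poor. The fallback sets out from dione 6 and returns at alcohol 7, replacing desymmetrisation by resolution.
   - Mono-reduction with NaBH4 (MeOH/CH2Cl2, −78 °C) and chromatographic separation of the diastereomers would give the racemic cis-hydroxy ketone F7.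
   - Lipase-catalysed acylation (Amano lipase PS or CAL-B, vinyl acetate, MTBE, 35 °C) should acetylate the R carbinol preferentially, giving the (1R,2R)-acetate F8 and leaving 7 unreacted, to be separated by chromatography.

3. Step 4. The electron-rich, hindered peroxide may decompose by electron transfer, may not form cleanly in step 3, or may be attacked by the enolate oxygen instead of carbon. The fallback sets out from dione 5 and acid 3 and returns at ester 6. It forms the C7–O bond first and the ester second.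
   - Dione 5 would be hydroxylated with dimethyldioxirane (acetone, 0 °C) to the hydroxy dione F9.
   - Acid 3 would be converted under neutral conditions (1-chloro-N,N,2-trimethylprop-1-en-1-amine, CH2Cl2) into the aroyl chloride F10.
   - Acylation of the tertiary alcohol of F9 with F10 (Et3N, DMAP, CH2Cl2, 0 °C → rt) would give 6.

**Further compounds**

F1 | step 10 | (1S,2S)-2-[(tert-butyldimethylsilyl)oxy]-1-methyl-6-oxocyclohex-4-en-1-yl 2,4-bis(methoxymethoxy)-6-methylbenzoate | C1=CC[C@H](O[Si](C)(C)C(C)(C)C)[C@](C)(OC(=O)c2c(C)cc(OCOC)cc2OCOC)C1=O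
F2 | step 10 | (2E)-tert-butyldimethyl(pent-2-en-4-yn-1-yloxy)silane | CC(C)(C)[Si](C)(C)OC/C=C/C#C
F3 | step 10 | (1S,2S)-2-[(tert-butyldimethylsilyl)oxy]-4-[(3E)-5-[(tert-butyldimethylsilyl)oxy]pent-3-en-1-yn-1-yl]-1-methyl-6-oxocyclohexyl 2,4-bis(methoxymethoxy)-6-methylbenzoate, both C4 epimers | CC(C)(C)[Si](C)(C)OC/C=C/C#CC1C[C@H](O[Si](C)(C)C(C)(C)C)[C@](C)(OC(=O)c2c(C)cc(OCOC)cc2OCOC)C(=O)C1
F4 | step 10 | (1S,2S,5Z)-2-[(tert-butyldimethylsilyl)oxy]-4-[(3E)-5-[(tert-butyldimethylsilyl)oxy]pent-3-en-1-yn-1-yl]-5-(hydroxymethylidene)-1-methyl-6-oxocyclohexyl 2,4-bis(methoxymethoxy)-6-methylbenzoate, both C4 epimers | CC(C)(C)[Si](C)(C)OC/C=C/C#CC1C[C@H](O[Si](C)(C)C(C)(C)C)[C@](C)(OC(=O)c2c(C)cc(OCOC)cc2OCOC)C(=O)/C1=C\O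
F5 | step 10 | (6S,7S)-6-[(tert-butyldimethylsilyl)oxy]-3-[(1E)-3-[(tert-butyldimethylsilyl)oxy]prop-1-en-1-yl]-7-methyl-8-oxo-4a,5,6,7-tetrahydro-8H-isochromen-7-yl 2,4-bis(methoxymethoxy)-6-methylbenzoate, both C4a epimers | CC(C)(C)[Si](C)(C)OC/C=C/C1=CC2C[C@H](O[Si](C)(C)C(C)(C)C)[C@](C)(OC(=O)c3c(C)cc(OCOC)cc3OCOC)C(=O)C2=CO1
F6 | step 10 | (6S,7S)-6-hydroxy-3-[(1E)-3-hydroxyprop-1-en-1-yl]-7-methyl-8-oxo-4a,5,6,7-tetrahydro-8H-isochromen-7-yl 2,4-bis(methoxymethoxy)-6-methylbenzoate, both C4a epimers | OC/C=C/C1=CC2C[C@H](O)[C@](C)(OC(=O)c3c(C)cc(OCOC)cc3OCOC)C(=O)C2=CO1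
F7 | step 5 | racemic cis-2-hydroxy-1-methyl-6-oxocyclohexyl 2,4-bis(methoxymethoxy)-6-methylbenzoate, (1S,2S) and (1R,2R) | C1CC[C@H](O)[C@](C)(OC(=O)c2c(C)cc(OCOC)cc2OCOC)C1=O.C1CC[C@@H](O)[C@@](C)(OC(=O)c2c(C)cc(OCOC)cc2OCOC)C1=O
F8 | step 5 | (1R,2R)-2-acetoxy-1-methyl-6-oxocyclohexyl 2,4-bis(methoxymethoxy)-6-methylbenzoate | C1CC[C@@H](OC(C)=O)[C@@](C)(OC(=O)c2c(C)cc(OCOC)cc2OCOC)C1=O
F9 | step 4 | 2-hydroxy-2-methylcyclohexane-1,3-dione | CC1(O)C(=O)CCCC1=O
F10 | step 4 | 2,4-bis(methoxymethoxy)-6-methylbenzoyl chloride | COCOc1cc(OCOC)cc(C)c1C(Cl)=O
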